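**Remark (numbering and configuration):** ring atoms are numbered as in p-menthane: C1 = ring C bearing CH2O (C7), C2 = C=O, C3 = CH–O(4-hydroxytigloyl), C4 = CH–isopropyl (C8), C5 = CH–O(isobutyryl), C6 = CH=. The SMILES is read as 3R,4S,5S, i.e. 3-O/4-iPr trans and 4-iPr/5-O cis.

## Retrosynthetic overview

1. Target ⇐ removal of two TBS ethers ⇐ hydrogenation of a C4 isopropenyl group ⇐ Mitsunobu inversion at C5 with isobutyric acid ⇐ all-trans 5-hydroxy-4-isopropenyl enone that already carries the C3 ester.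
2. Key disconnection C4–C5: a Me2AlCl-promoted type I carbonyl-ene cyclisation of an acyclic (2Z)-4-oxo-2-enal onto a Me2C=CH– group closes the cyclohexenone (the only ring of the target, so the last one closed) and creates C4, C5, the C5 hydroxyl and the isopropenyl group in one operation.
3. Enabling feature: C2(=O)–C1=C6–C5(O) is a cis-1,4-dioxygenated but-2-ene, i.e. an opened furan, and C5(OH)–C4–C8 is a homoallylic-alcohol (isopulegol-type) ene retron. The only stereocentre of the precursor, C3, is allylic to the ene donor and relays its configuration by A(1,3) strain.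
4. Oxo-enal ⇐ singlet-oxygen opening of a 2,3-disubstituted furan (temporary ring; furan C2, C3, C4, C5 become C2, C1, C6, C5) ⇐ esterification of an (R)-furyl carbinol with TBS-protected (E)-4-hydroxytiglic acid (made by Wittig) ⇐ catalytic asymmetric furyl transfer to prenal. Furan-3-ylmethanol and prenal together supply all ten skeletal carbons.
5. Ring order: furan (purchased, opened in step 7), then the six-membered carbocycle (step 8).

Key step: step 8

## Route

Step 1
Reactants: 1 2-[(tert-butyldimethylsilyl)oxy]acetaldehyde; 2 ethyl 2-(triphenyl-λ5-phosphanylidene)propanoate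
Product: 3 ethyl (2E)-4-[(tert-butyldimethylsilyl)oxy]-2-methylbut-2-enoate
Conditions: CH2Cl2, rt
Reagents that add atoms: none
Why: Wittig olefination with a stabilised α-methyl ylide should be E-selective, which fixes the tiglate geometry (ester trans to CH2OTBS).

Step 2
Reactants: 3 ethyl (2E)-4-[(tert-butyldimethylsilyl)oxy]-2-methylbut-2-enoate
Product: 4 (2E)-4-[(tert-butyldimethylsilyl)oxy]-2-methylbut-2-enoic acid
Conditions: LiOH·H2O, THF/MeOH/H2O, 0 °C → rt; then 1 M HCl to pH 4, 0 °C
Reagents that add atoms: lithium hydroxide, [Li+].[OH-]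
Why: Ester saponification (BAc2) that a primary TBS ether and the trisubstituted alkene geometry should survive.

Step 3
Reactants: 5 furan-3-ylmethanol
Product: 6 tert-butyl(furan-3-ylmethoxy)dimethylsilane
Conditions: TBSCl, imidazole, DMF, rt
Reagents that add atoms: tert-butyldimethylsilyl chloride, CC(C)(C)[Si](C)(C)Cl
Why: Standard silylation of a primary alcohol; it masks the future C7 hydroxyl through to the last step.

Step 4
Reactants: 6 tert-butyl(furan-3-ylmethoxy)dimethylsilane
Product: 7 [(2-bromofuran-3-yl)methoxy](tert-butyl)dimethylsilane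
Conditions: NBS, DMF, −20 → 0 °C, dark; used without storage
Reagents that add atoms: N-bromosuccinimide, O=C1CCC(=O)N1Br
Why: Electrophilic aromatic bromination of a 3-alkylfuran should occur at the α-position next to the substituent (C2), which defines the site of the later metalation.

Step 5
Reactants: 7 [(2-bromofuran-3-yl)methoxy](tert-butyl)dimethylsilane; 8 3-methylbut-2-enal
Product: 11 (1R)-1-[3-({[tert-butyl(dimethyl)silyl]oxy}methyl)furan-2-yl]-3-methylbut-2-en-1-ol, via 2-furyllithium 9 (not isolated), via ethyl(2-furyl)zinc 10 (not isolated)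
Conditions: n-BuLi, t-BuOMe, −78 °C; EtZnCl, −78 → 0 °C; TEEDA; (−)-MIB (10 mol %), toluene; 8, 0 °C; aq NH4Cl
Reagents that add atoms: none
Why: Catalytic asymmetric (hetero)aryl transfer from a mixed ethyl(heteroaryl)zinc to an aldehyde: Br/Li exchange at −78 °C should outrun O→C silyl migration, TEEDA sequesters LiCl to suppress the racemic background, and the (−)-MIB–zinc catalyst is expected to deliver the furyl group to the Si face of the enal, setting C3 as R (sense to be confirmed by Mosher analysis).

Step 6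
Reactants: 11 (1R)-1-[3-({[tert-butyl(dimethyl)silyl]oxy}methyl)furan-2-yl]-3-methylbut-2-en-1-ol; 4 (2E)-4-[(tert-butyldimethylsilyl)oxy]-2-methylbut-2-enoic acid
Product: 12 (1R)-1-[3-({[tert-butyl(dimethyl)silyl]oxy}methyl)furan-2-yl]-3-methylbut-2-en-1-yl (2E)-4-[(tert-butyldimethylsilyl)oxy]-2-methylbut-2-enoate
Conditions: DCC, DMAP (cat.), CH2Cl2, 0 °C → rt; chromatography on Et3N-deactivated silica
Reagents that add atoms: none
Why: Steglich esterification acylates the O–H bond only, so the C3 configuration is retained and the final C3 ester is in place before the ring exists; neutral conditions avoid ionisation of the furyl/allyl ester.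

Step 7
Reactants: 12 (1R)-1-[3-({[tert-butyl(dimethyl)silyl]oxy}methyl)furan-2-yl]-3-methylbut-2-en-1-yl (2E)-4-[(tert-butyldimethylsilyl)oxy]-2-methylbut-2-enoate
Product: 14 (2Z,5R)-3-({[tert-butyl(dimethyl)silyl]oxy}methyl)-7-methyl-1,4-dioxoocta-2,6-dien-5-yl (2E)-4-[(tert-butyldimethylsilyl)oxy]-2-methylbut-2-enoate, via furan endoperoxide 13 (not isolated)
Conditions: O2, tetraphenylporphyrin (cat.), visible light, CH2Cl2, −78 °C; then Me2S, −78 → 0 °C; cold short silica plug, used at once
Reagents that add atoms: oxygen, O=O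
Why: [4+2] cycloaddition of singlet oxygen to the furan followed by reduction of the endoperoxide unmasks the cis-enedione with the Z geometry inherited from the ring; the furan should react much faster than the trisubstituted alkene, which is deactivated by the allylic acyloxy group.

Step 8
Reactants: 14 (2Z,5R)-3-({[tert-butyl(dimethyl)silyl]oxy}methyl)-7-methyl-1,4-dioxoocta-2,6-dien-5-yl (2E)-4-[(tert-butyldimethylsilyl)oxy]-2-methylbut-2-enoate
Product: 15 (1R,5R,6S)-3-({[tert-butyl(dimethyl)silyl]oxy}methyl)-5-hydroxy-2-oxo-6-(prop-1-en-2-yl)cyclohex-3-en-1-yl (2E)-4-[(tert-butyldimethylsilyl)oxy]-2-methylbut-2-enoate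
Conditions: Me2AlCl (2.5 equiv), CH2Cl2, −78 → −40 °C; aq Rochelle salt
Reagents that add atoms: none
Why: Me2AlCl activates the aldehyde carbon (C5) of the Z-oxo-enal, C4 of the Me2C=CH unit adds to it and an allylic methyl hydrogen is transferred to oxygen in a Lewis-acid type I intramolecular carbonyl-ene reaction, the closest known type being the citronellal-to-isopulegol cyclisation. The six-membered carbocycle is closed as a 6-exo-trig attack on the aldehyde carbon with the ene double bond left exocyclic as the isopropenyl group, and the Z C1=C6 geometry inherited from the furan holds C5 within reach of C4. C4 is controlled by allylic 1,3-strain: the Z-methyl of the Me2C= group forces the C3–H into the alkene plane, so the tether reaches the face of C4 anti to the C3 acyloxy group and the 3,4-trans relation should result. C5 is controlled by a half-chair transition state in which the aluminium-bound oxygen of the s-trans aldehyde points outward (pseudo-equatorial) and gauche to the equatorial Me2C= unit, which should give the 4,5-trans, all-equatorial alcohol. The step needs attack at the aldehyde rather than conjugate attack at C6 or ionisation of the C3 ester: the former would be a 5-endo-trig closure and the latter is disfavoured by the adjacent C2 ketone, while Me2AlCl scavenges the proton and so suppresses Prins-type chloride capture.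

Step 9
Reactants: 15 (1R,5R,6S)-3-({[tert-butyl(dimethyl)silyl]oxy}methyl)-5-hydroxy-2-oxo-6-(prop-1-en-2-yl)cyclohex-3-en-1-yl (2E)-4-[(tert-butyldimethylsilyl)oxy]-2-methylbut-2-enoate; 16 2-methylpropanoic acid
Product: 17 (1R,5S,6S)-3-({[tert-butyl(dimethyl)silyl]oxy}methyl)-5-[(2-methylpropanoyl)oxy]-2-oxo-6-(prop-1-en-2-yl)cyclohex-3-en-1-yl (2E)-4-[(tert-butyldimethylsilyl)oxy]-2-methylbut-2-enoate
Conditions: PPh3, DIAD, toluene, 0 °C → rt
Reagents that add atoms: none
Why: Mitsunobu esterification should displace the equatorial C5 oxyphosphonium by SN2 with inversion, giving the isobutyrate cis to the C4 substituent in the same step; SN2' at the fully substituted C1 and participation by the C3 ester (cis to the leaving group) are not available.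

Step 10
Reactants: 17 (1R,5S,6S)-3-({[tert-butyl(dimethyl)silyl]oxy}methyl)-5-[(2-methylpropanoyl)oxy]-2-oxo-6-(prop-1-en-2-yl)cyclohex-3-en-1-yl (2E)-4-[(tert-butyldimethylsilyl)oxy]-2-methylbut-2-enoate
Product: 18 (1R,5S,6S)-3-({[tert-butyl(dimethyl)silyl]oxy}methyl)-5-[(2-methylpropanoyl)oxy]-2-oxo-6-(propan-2-yl)cyclohex-3-en-1-yl (2E)-4-[(tert-butyldimethylsilyl)oxy]-2-methylbut-2-enoate
Conditions: H2 (1 atm), RhCl(PPh3)3 (5 mol %), benzene, rt
Reagents that add atoms: none
Why: Homogeneous hydrogenation with Wilkinson's catalyst should reduce the 1,1-disubstituted isopropenyl alkene and leave the trisubstituted enone and tiglate alkenes untouched, as in the carvone-to-carvotanacetone reduction; no stereocentre is created.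

Step 11
Reactants: 18 (1R,5S,6S)-3-({[tert-butyl(dimethyl)silyl]oxy}methyl)-5-[(2-methylpropanoyl)oxy]-2-oxo-6-(propan-2-yl)cyclohex-3-en-1-yl (2E)-4-[(tert-butyldimethylsilyl)oxy]-2-methylbut-2-enoate
Product: 19 (1R,5S,6S)-3-(hydroxymethyl)-5-[(2-methylpropanoyl)oxy]-2-oxo-6-(propan-2-yl)cyclohex-3-en-1-yl (2E)-4-hydroxy-2-methylbut-2-enoate (CNP0254776.1)
Conditions: HF·pyridine, pyridine, THF, 0 °C → rt
Reagents that add atoms: none
Why: Buffered fluoride desilylation should cleave both primary TBS ethers without ester migration, elimination or epimerisation at C3.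

## Compound list

1 | 2-[(tert-butyldimethylsilyl)oxy]acetaldehyde | CC(C)(C)[Si](C)(C)OCC=O | starting material
2 | ethyl 2-(triphenyl-λ5-phosphanylidene)propanoate | CCOC(=O)C(C)=P(c1ccccc1)(c1ccccc1)c1ccccc1 | starting material
3 | ethyl (2E)-4-[(tert-butyldimethylsilyl)oxy]-2-methylbut-2-enoate | C/C(=C\CO[Si](C)(C)C(C)(C)C)C(=O)OCC | intermediate
4 | (2E)-4-[(tert-butyldimethylsilyl)oxy]-2-methylbut-2-enoic acid | C/C(=C\CO[Si](C)(C)C(C)(C)C)C(=O)O | intermediate
5 | furan-3-ylmethanol | OCc1ccoc1 | starting material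
6 | tert-butyl(furan-3-ylmethoxy)dimethylsilane | CC(C)(C)[Si](C)(C)OCc1ccoc1 | intermediate
7 | [(2-bromofuran-3-yl)methoxy](tert-butyl)dimethylsilane | CC(C)(C)[Si](C)(C)OCc1ccoc1Br | intermediate
8 | 3-methylbut-2-enal (prenal) | CC(C)=CC=O | starting material
9 | [3-({[tert-butyl(dimethyl)silyl]oxy}methyl)furan-2-yl]lithium | [Li]c1occc1CO[Si](C)(C)C(C)(C)C | intermediate
10 | ethyl[3-({[tert-butyl(dimethyl)silyl]oxy}methyl)furan-2-yl]zinc | CC[Zn]c1occc1CO[Si](C)(C)C(C)(C)C | intermediate
11 | (1R)-1-[3-({[tert-butyl(dimethyl)silyl]oxy}methyl)furan-2-yl]-3-methylbut-2-en-1-ol | CC(C)=C[C@@H](O)c1occc1CO[Si](C)(C)C(C)(C)C | intermediate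
12 | (1R)-1-[3-({[tert-butyl(dimethyl)silyl]oxy}methyl)furan-2-yl]-3-methylbut-2-en-1-yl (2E)-4-[(tert-butyldimethylsilyl)oxy]-2-methylbut-2-enoate | C/C(=C\CO[Si](C)(C)C(C)(C)C)C(=O)O[C@H](C=C(C)C)c1occc1CO[Si](C)(C)C(C)(C)C | intermediate
13 | furan endoperoxide of 12: 2,3,7-trioxabicyclo[2.2.1]hept-5-ene carrying the C3 ester side chain at bridgehead C1 and CH2OTBS at C6 (both bridgehead-face isomers, side-chain centre unchanged) | C/C(=C\CO[Si](C)(C)C(C)(C)C)C(=O)O[C@H](C=C(C)C)C12OOC(O1)C=C2CO[Si](C)(C)C(C)(C)C | intermediate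
14 | (2Z,5R)-3-({[tert-butyl(dimethyl)silyl]oxy}methyl)-7-methyl-1,4-dioxoocta-2,6-dien-5-yl (2E)-4-[(tert-butyldimethylsilyl)oxy]-2-methylbut-2-enoate | O=C/C=C(/CO[Si](C)(C)C(C)(C)C)C(=O)[C@H](OC(=O)/C(C)=C/CO[Si](C)(C)C(C)(C)C)C=C(C)C | intermediate
15 | (1R,5R,6S)-3-({[tert-butyl(dimethyl)silyl]oxy}methyl)-5-hydroxy-2-oxo-6-(prop-1-en-2-yl)cyclohex-3-en-1-yl (2E)-4-[(tert-butyldimethylsilyl)oxy]-2-methylbut-2-enoate (3-O, 4-isopropenyl and 5-OH all trans) | C/C(=C\CO[Si](C)(C)C(C)(C)C)C(=O)O[C@H]1C(=O)C(CO[Si](C)(C)C(C)(C)C)=C[C@@H](O)[C@@H]1C(C)=C | intermediate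
16 | 2-methylpropanoic acid (isobutyric acid) | CC(C)C(=O)O | starting material
17 | (1R,5S,6S)-3-({[tert-butyl(dimethyl)silyl]oxy}methyl)-5-[(2-methylpropanoyl)oxy]-2-oxo-6-(prop-1-en-2-yl)cyclohex-3-en-1-yl (2E)-4-[(tert-butyldimethylsilyl)oxy]-2-methylbut-2-enoate | C/C(=C\CO[Si](C)(C)C(C)(C)C)C(=O)O[C@H]1C(=O)C(CO[Si](C)(C)C(C)(C)C)=C[C@H](OC(=O)C(C)C)[C@@H]1C(C)=C | intermediate
18 | (1R,5S,6S)-3-({[tert-butyl(dimethyl)silyl]oxy}methyl)-5-[(2-methylpropanoyl)oxy]-2-oxo-6-(propan-2-yl)cyclohex-3-en-1-yl (2E)-4-[(tert-butyldimethylsilyl)oxy]-2-methylbut-2-enoate | C/C(=C\CO[Si](C)(C)C(C)(C)C)C(=O)O[C@H]1C(=O)C(CO[Si](C)(C)C(C)(C)C)=C[C@H](OC(=O)C(C)C)[C@@H]1C(C)C | intermediate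
19 | (1R,5S,6S)-3-(hydroxymethyl)-5-[(2-methylpropanoyl)oxy]-2-oxo-6-(propan-2-yl)cyclohex-3-en-1-yl (2E)-4-hydroxy-2-methylbut-2-enoate | C/C(=C\CO)C(=O)O[C@H]1C(=O)C(CO)=C[C@H](OC(=O)C(C)C)[C@@H]1C(C)C | target

## Step count and risks

Total steps: 11. Longest linear sequence: 9 (steps 3–11, from furan-3-ylmethanol).

Steps most likely to fail:

1. Step 8 (ene ring closure). The developing C8 cation may be diverted before hydrogen transfer (capture by chloride or by the C3 ester carbonyl, proton loss toward the tetrasubstituted alkene), or the enedione may isomerise Z→E before cyclising; facial control at the aldehyde may also be incomplete. Fallback, setting out from 14: a SnBr4-induced Prins cyclisation (CH2Cl2, −78 °C) accepts the cation and captures it with bromide to give the 8-bromo-p-menthane carbinol F1. Radical debromination (Bu3SnH, AIBN, benzene, 80 °C) then gives the isopropyl carbinol F2, so the hydrogenation of step 10 is no longer needed. Mitsunobu esterification of F2 with 16 as in step 9 returns to the route at 18.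

2. Step 5 (asymmetric furyl transfer). Salt-promoted background addition or weak enantiofacial discrimination of a β,β-disubstituted enal may erode the enantiomeric purity, and the 2-furyllithium may decompose or undergo silyl migration before transmetalation. Fallback with reversed polarity, setting out from 5: alkoxide-directed C2-lithiation (n-BuLi, 2.2 equiv, THF) and formylation with DMF give 3-(hydroxymethyl)furan-2-carbaldehyde F3. Silylation (TBSCl, imidazole) gives the silyl ether aldehyde F4. (+)-MIB-catalysed addition of bis(2-methylprop-1-enyl)zinc (from the Grignard reagent and ZnCl2) to this aromatic aldehyde, the best substrate class for the catalyst, returns to the route at 11.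

3. Step 9 (Mitsunobu inversion). SN2 displacement at the hindered allylic C5 carbinol by a weakly acidic aliphatic acid may be slow, so that elimination or recovered alcohol dominates. Fallback, setting out from 15, decouples inversion from acylation: Mitsunobu reaction with the more acidic chloroacetic acid gives the inverted chloroacetate F5. Selective dechloroacetylation (thiourea, NaHCO3, EtOH) gives the 4,5-cis alcohol F6. Acylation with isobutyryl chloride (pyridine, DMAP, CH2Cl2) with retention returns to the route at 17.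

## Further compounds

F1 | step 8 | (1R,5R,6S)-6-(2-bromopropan-2-yl)-3-({[tert-butyl(dimethyl)silyl]oxy}methyl)-5-hydroxy-2-oxocyclohex-3-en-1-yl (2E)-4-[(tert-butyldimethylsilyl)oxy]-2-methylbut-2-enoate | C/C(=C\CO[Si](C)(C)C(C)(C)C)C(=O)O[C@H]1C(=O)C(CO[Si](C)(C)C(C)(C)C)=C[C@@H](O)[C@@H]1C(C)(C)Br
F2 | step 8 | (1R,5R,6S)-3-({[tert-butyl(dimethyl)silyl]oxy}methyl)-5-hydroxy-2-oxo-6-(propan-2-yl)cyclohex-3-en-1-yl (2E)-4-[(tert-butyldimethylsilyl)oxy]-2-methylbut-2-enoate | C/C(=C\CO[Si](C)(C)C(C)(C)C)C(=O)O[C@H]1C(=O)C(CO[Si](C)(C)C(C)(C)C)=C[C@@H](O)[C@@H]1C(C)C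
F3 | step 5 | 3-(hydroxymethyl)furan-2-carbaldehyde | O=Cc1occc1CO
F4 | step 5 | 3-({[tert-butyl(dimethyl)silyl]oxy}methyl)furan-2-carbaldehyde | O=Cc1occc1CO[Si](C)(C)C(C)(C)C
F5 | step 9 | (1R,5S,6S)-3-({[tert-butyl(dimethyl)silyl]oxy}methyl)-5-[(chloroacetyl)oxy]-2-oxo-6-(prop-1-en-2-yl)cyclohex-3-en-1-yl (2E)-4-[(tert-butyldimethylsilyl)oxy]-2-methylbut-2-enoate | C/C(=C\CO[Si](C)(C)C(C)(C)C)C(=O)O[C@H]1C(=O)C(CO[Si](C)(C)C(C)(C)C)=C[C@H](OC(=O)CCl)[C@@H]1C(C)=C
F6 | step 9 | (1R,5S,6S)-3-({[tert-butyl(dimethyl)silyl]oxy}methyl)-5-hydroxy-2-oxo-6-(prop-1-en-2-yl)cyclohex-3-en-1-yl (2E)-4-[(tert-butyldimethylsilyl)oxy]-2-methylbut-2-enoate | C/C(=C\CO[Si](C)(C)C(C)(C)C)C(=O)O[C@H]1C(=O)C(CO[Si](C)(C)C(C)(C)C)=C[C@H](O)[C@@H]1C(C)=C
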